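(The earlier runs and the new flask are calculated from invented constants.)

Watch the gap in the balance after target has peaked.

| flask | starting material | reagent | second substrate | remark | time |
|---|---|---|---|---|---|
| Friday's | 0.076 M | 0.60 equiv | 0.50 equiv | the very flask that is asked about, followed so far |  |
| Monday's | 0.076 M | 1.2 equiv | 0.50 equiv | run made earlier |  |
| flask | 0.076 M | 0.600 equiv | 0.500 equiv |  | 4.0 h |

Friday's run (percent of the starting material charged)

| time / h | target / % | starting material / % |
|---|---|---|
| 0.200 | 35.7 | 63.8 |
| 0.333 | 44.5 | 55.2 |
| 0.500 | 48.6 | 48.5 |
| 0.833 | 51.3 | 45.7 |
| 1.33 | 51.9 | 42.3 |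
| 2.50 | 46.1 | 45.4 |

Monday's run (percent of the starting material charged)

| time / min | target / % | starting material / % |
|---|---|---|
| 6.00 | 43.4 | 55.3 |
| 15.0 | 65.0 | 32.6 |
| 30.0 | 80.6 | 17.6 |
| 50.0 | 84.6 | 12.2 |
| 60.0 | 86.1 | 8.7 |
| 80.0 | 86.6 | 5.3 |

(standard deviation of a reading: 1 percentage point)

1. target, in percent of the starting material first charged, at 4.0 h
2. the option that brings most further target ("none" if no option brings more than 2 percentage points) (violet / grey / amber / ochre / none)
3. target present, with what was taken out counted in, in percent of the starting material first charged, after violet
4. target present, with what was taken out counted in, in percent of the starting material first charged, after grey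

- violet: at 4.0 h add reagent, 50.0 % of the amount charged, then wait 8.0 h
- grey: at 4.0 h take out 90 % of the target then present, then wait 8.0 h
- amber: change nothing and wait 8.0 h more
- ochre: at 4.0 h add starting material, 50.0 % of the amount charged, then wait 8.0 h

- what is taken out of target is counted as made
- additions bring no volume worth counting

In Friday's flask starting material stood at 45.7 %, 42.3 % and 45.4 % from 0.833 h on. In Monday's flask, with 1.2 equiv of reagent, it fell lower, to 5.3 %. So I took reagent as the limiting reagent on Friday.

In Friday's flask target then fell, and at 2.50 h target and starting material together lacked 8.50 %. I took this loss as first order in c(target). I divided the gap by the target reading, used as the run's mean, and by the time. That gave 0.0738 h⁻¹, a reading I called the loss constant: the share of the target present that disappears per hour.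

From the last reading it gave me 41.3 % at 4.0 h. Over the wait of 8.0 h, I reckoned target to keep 55.4 % of itself. Friday's reagent had converted 54.6 % of starting material, so I counted violet as making 27.3 % at once. I then reckoned violet to end at 38.0 % and grey at 39.4 %. Violet and grey both lay below 41.3 %. I counted amber and ochre as making no target, which put each at 22.9 %. So I chose none.

The forecast gave 41.5 %, violet, 49 % after violet and 40 % after grey. Of the loss it said “I assume it is consumed by the second substrate”. It differed from me on violet.

The flask gave 42.1 % at 4.0 h, and the best option was none. Violet ended at 37.6 %, 11 percentage points under the forecast, and grey at 40.2 %.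

    starting material + reagent → target (k = 1.38 L mol⁻¹ min⁻¹)
    second substrate + reagent → second product (k = 0.132 L mol⁻¹ min⁻¹)
    target → over-reaction product (k = 0.00127 min⁻¹)

In the flask at 4.00 h reagent stood at 0 % and over-reaction product at 14.1 %. The loss constant took 42.1 % down to 23.3 % for amber. The neighbouring flask with 0.150 equiv of reagent held target and over-reaction product summing to 14.3 % at 4.0 h. Counted in percent of the starting material charged, the loss constant kept 10.6 % as target out of that sum, and that flask held 10.7 % of target.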